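Its constants were chosen freely.

A neighbour run puts 0.92 M of partner on the same racemate where this flask puts 0.230 M, so for either flask the question is what share of a portion reaches the left-handed substrate.

left-handed substrate 0.23 M; partner 0.230 M (in portions, 4); right-handed substrate 0.23 M; time 15 d; the portions of partner follow each other after 20 h, the first at the start

    partner + left-handed substrate → left-handed product (k1 = 0.0026 /M/min)
    partner + right-handed substrate → right-handed product (k2 = 0.0014 /M/min)
    partner → decomposed reagent (k3 = 2.1 × 10⁻⁴ /min)
    partner → decomposition product (k4 = 8.8 × 10⁻⁸ /min)
    2 partner → self-condensation product (k5 = 0.011 /M/min)

- partner is single-handed; left-handed substrate and right-handed substrate are mirror images of each other, charged as a racemate, each of them at the stated concentration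
- where a step has two of a species, its rate is k times that concentration squared, and two are used at each turn
- the reaction counts as stopped when no species that holds the left-handed substrate and right-handed substrate together changes by six tenths of a point or more over the second half of the time
- run time (flask): 15 d
- the handed part of partner does not stay in what it makes, so the products of the two hands are mirror images too

1. the state of affairs at 15 d: stopped, and by what, or still going (forward and back rates have come level / it is still moving / all of the left-handed substrate has reacted / the partner has run out first)
2. amount of left-handed product at 15 d, in percent of the left-handed substrate and right-handed substrate together charged

Two rates compete for partner. The steps first order in partner (pseudo-first-order, substrates held at their means) take it at a rate a, and self-condensation takes a fresh portion of 0.0575 M at w = 0.00126 /min. At the charged substrate levels a is 0.00113 /min, and a first pass gives 0.0817 M of left-handed product. Taking each substrate at the mean of its start and end, the right hand following in proportion to its constant, lowers a to 9.93 × 10⁻⁴ /min. A portion's life, 1/a = 16.8 h, is shorter than the gap of 20 h, so portions are reckoned separately, which ignores the remainder from the one before.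

The ratio of self-condensation to first-order loss at the landing of a portion, x = w/a = 1.27, is the quantity to carry. Integrating the decay of a portion gives ln(1 + x)/x, here 64.5%, as the share taken by the first-order steps. The left-handed substrate takes 49.5% of that, so left-handed product comes to 16.0%. The partner should be down to about 9.91 × 10⁻¹⁰ M by the end, with left-handed substrate remaining.

The forecast gives the partner has run out first and 14.8%, lower than this reckoning, and its grounds begin: “Each portion of partner is gone within a day or two”.

The flask gives the partner has run out first and 14.8%, 1.2 percentage points under the reckoning. Its self-condensation product of 0.0471 M holds 41.0% of the partner, against 35.5% from x. In the neighbour with 0.92 M, the read substrates give x = 5.58, and ln(1 + x)/x then predicts 32.2% of left-handed product, where that flask reads 27.8%.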